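I decided not to follow the flask through time, but to ask where target stops growing.

electrophile 0.10 M; nucleophile 0.200 M; buffer base 0.0200 M; buffer acid 0.0300 M; time 6.0 min

    electrophile + nucleophile → acid + target + leaving group (k1 = 0.0204 M⁻¹ s⁻¹)
    protonated nucleophile ⇌ nucleophile + acid, settled at all times (K2 = 1.6 × 10⁻⁸ M)
    buffer acid ⇌ buffer base + acid, settled at all times (K3 = 2.5 × 10⁻¹⁰ M)
    nucleophile ⇌ dormant form (K4 = 0.18, k4 = 0.00347 s⁻¹)
    electrophile + target → side product (k5 = 0.0666 M⁻¹ s⁻¹)

- acid is the free proton; pH is minus the decimal logarithm of its molar concentration
- a species is counted by the electrophile in it: one side product counts as two
- run time (flask): 6.0 min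

* amount of target at 6.0 min, in percent of the electrophile charged
* amount of side product at 6.0 min, in percent of the electrophile charged

Target is made at a rate proportional to electrophile times nucleophile and spent at a rate proportional to electrophile times target, so electrophile cancels where the two rates meet. Target then equals the selectivity factor (main rate constant over side rate constant) times the nucleophile present. With the whole nucleophile charge free, this target ceiling, in fractions of the electrophile charge, is 61.3%; in any moment it scales with the fraction of nucleophile still free. With electrophile as charged, target's half-life against the side step in this flask is 1.7 min, shorter than the 6.0 min run, so I assumed that target would reach the ceiling by the end, although that half-life lengthens as electrophile is used up.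

I guessed that half of the electrophile charge had passed the main step. Each pass takes one nucleophile and frees one acid. Buffer base takes that acid first, since its 2.5 × 10⁻¹⁰ M lies below the 1.6 × 10⁻⁸ M of protonated nucleophile, and each acid beyond it takes a second nucleophile. Dividing the remainder by 1.18 for the dormant form left 50.8% free. So I committed to target 31.1% and, counted double, side product 37.7%.

The forecast gave 27.5% and 47%, reasoning that “released protons tie up the nucleophile”. The simulation gives 27.5% and 48.9%.

Side product stands 11 percentage points above my figure. At 6.00 min this flask holds 47.9% of its nucleophile, which puts the ceiling at 29.4%, with target just under it and still made 1.07 times as fast as it is used up.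

In the neighbour flask with 0.080 M of nucleophile, the full ceiling is 24.5%, and the 42.9% of its own charge left there brings it to 10.5%. The computed target in that flask is 11.7%.

(The numbers of this flask are those of an exercise; the flask was simulated.)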